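## Structural features

The target 12 is an indole: a benzene ring (C3a, C4 to C7, C7a) fused through the C3a–C7a bond to a pyrrole ring (N1, C2, C3). It carries bromine at C2 on the pyrrole ring and at C4 and C6 on the benzene ring, a free N–H and an unsubstituted C3. There is no stereocentre; the only stereochemical event in the route is a transient racemic carbinol at C3 that dehydration erases. Once the C–Br bonds are present they exclude alkyllithium reagents, dissolving metals, catalytic hydrogenation and any conditions under which low-valent transition metals insert into C–Br. The 2-bromoindole unit is the most fragile part, being open to hydrolysis to the oxindole in hot acid and to electrophilic attack at the free C3. The real difficulty is regiochemical: electrophilic bromination of an indole goes to C3 first, so neither the meta-related C4/C6 pair nor a C2 bromine beside a free C3–H can be made by direct halogenation. The key step uses the fact that N1 (on C7a) and C3 (on C3a) are ortho substituents of the benzene ring while the C4 bromine is the direct neighbour of C3a. An aryne with its triple bond between C3a and C7a is therefore polarised so that nitrogen enters at C7a and the carbanion left at C3a closes onto a two-atom tether.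

## Logic of the disconnections

12 to 11. The C2–Br bond is cut back to a C2–B bond. An ipso exchange at boron places bromine where free electrophilic bromine would not go (it would choose C3), and it leaves the fragile 2-bromoindole to the last step. The forward step needs the CuBr2 exchange to be faster than electrophilic attack at C3 and faster than protodeboronation.

11 to 10. The C2–B bond is cut back to C2–H. In an N–H indole the C–H next to nitrogen is the most reactive towards the [Ir(OMe)(cod)]2/bipyridine borylation catalyst, and here every other ring C–H is shielded: C5–H lies between two bromines, C7–H is ortho to one, C3–H is peri to the C4 bromine. This reduces the problem to 10, which carries only the benzene-ring bromines. The forward step needs a catalyst that ignores C–Br bonds and a limited boron charge so that a second borylation does not start.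

10 to 8 (through 9). Water is formally added back across C2–C3 and the nitrogen is re-protected as its tert-butyl carbamate. This is the oxidation level that results when an aryl anion adds to an aldehyde. The forward step asks one acid treatment to remove the carbamate and dehydrate the benzylic alcohol without oligomerising the indole.

8 to 5 and 6 (through 7). The N1–C7a and C3–C3a bonds are cut, the two bonds that join the benzene ring to the five-membered ring. This leaves aryne 7 and the bifunctional partner 6, so one ring and two skeletal bonds form in a single metal-free operation. The atom mapping was checked and needs no correction: the silicon-bearing carbon of 5 becomes C7a and the triflate-bearing carbon becomes C3a, so the bromine ortho to the triflate ends at C4 and the para bromine at C6. The forward step needs nitrogen to attack the aryne carbon remote from bromine, and the ring closure must outrun protonation of the aryl anion and loss of the neighbouring bromide.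

5 to 1 (through 2, 3 and 4). The C–Si and O–S bonds are cut and silicon is replaced by bromine, which leads to the symmetric 1. Its two ortho bromines are equivalent, so O-silylation, one bromine–lithium exchange, retro-Brook silyl shift and O-triflation can be run in one flask. The forward step needs exchange at an ortho and not the para bromine, and only once.

## Other disconnections considered

Alternative 1: The cut is at C4–Br and C6–Br, with C2–Br traced back to an oxindole carbonyl. In the forward key step 5-aminoindolin-2-one A1 would take two equivalents of NBS at the two positions ortho to the amine, giving 5-amino-4,6-dibromoindolin-2-one A2. Diazotisation and reduction with H3PO2 would remove the amine to give 4,6-dibromoindolin-2-one A3, and POBr3 would convert the lactam into 12.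
- In favour: about three steps from A1, no protecting group, no transition-metal catalyst and no cryogenic organolithium. The C2 bromine comes from a carbonyl by an established dehydrative bromination, so no C2–H functionalisation is needed. On step count and on the way C2–Br is made this alternative is the better of the two.
- Against: NBS has three competing sites, namely the amine-activated C4 and C6, the enolisable C3 methylene and C7 ortho to the lactam nitrogen. The para-diamine-type ring is easily oxidised. Diazotising a hindered 2,6-dibromoaniline needs strongly acidic nitrosating conditions, which can also attack the active C3 methylene.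
- Comparison: the chosen plan carries the C4/C6 pattern in from 1 and makes no regiochemical decision on the benzene ring. It pays for this with the aryne regiochemistry and a two-step C2 bromination. Mechanistically the alternative relies on electrophilic substitution and the chosen plan on aryne polarisation.

Alternative 2: The cut is at C3a–C4 and C7–C7a, so the benzene ring is built onto a pyrrole. Remark on the chemistry: for methanol to be the molecule lost on aromatisation, the methoxy group is taken to sit on C4 of the pyrrole, which becomes C3a. In the forward key step 3,5-dibromo-2H-pyran-2-one A4 would act as the diene and the C4–C5 bond of tert-butyl 2-[(tert-butyldimethylsilyl)oxy]-4-methoxy-1H-pyrrole-1-carboxylate A5 as the dienophile in a Diels–Alder reaction. Extrusion of CO2 and elimination of methanol would give tert-butyl 4,6-dibromo-2-[(tert-butyldimethylsilyl)oxy]-1H-indole-1-carboxylate A6. Acid would then unmask A3, and POBr3 would give 12.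
- In favour: the polarity is matched, since the nucleophilic C5 of A5 meets the electrophilic C6 of A4, which places the pyrone C3 and C5 bromines at C4 and C6. C2 arrives already oxidised, so this alternative is also better than the chosen plan in needing no C–H borylation.
- Against: the C4–C5 bond of A5 belongs to an aromatic sextet and is a reluctant dienophile. A5 is more likely to react as a vinylogous silyl enol ether in a conjugate addition to A4 than in a cycloaddition. The heat needed for CO2 loss threatens the silyl ketene aminal and the carbamate. A5 is not commercial and needs its own preparation.
- Comparison: with the preparation of A4 and A5, the key step, the unmasking and the POBr3 step, the count is equal to or longer than that of the chosen plan. The chosen plan is more convergent because it closes the small ring onto a ready-made benzene ring from two cheap materials. The two plans are equal in fixing the bromine pattern within a building block.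

Alternative 3: The cut is at C2–C3 and N1–C2, with C2 and its bromine supplied by one reagent. In the forward key step Cs2CO3 would convert N-[3,5-dibromo-2-(bromomethyl)phenyl]-4-methylbenzenesulfonamide A7 into the aza-ortho-quinone methide N-(3,5-dibromo-6-methylidenecyclohexa-2,4-dien-1-ylidene)-4-methylbenzenesulfonamide A8. The tribromomethyl anion from bromoform A9 would add to its methylene carbon, and loss of two HBr with N–C2 closure would give 2,4,6-tribromo-1-tosyl-1H-indole A10. Detosylation would give 12.
- In favour: C2 arrives with its bromine, which is better than the chosen plan because no late C–H functionalisation is required. About four steps, equal to or slightly shorter than the chosen plan. Formal (4+1) annulations of aza-ortho-quinone methides with one-carbon nucleophiles are an established class.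
- Against: the tribromomethyl anion readily loses bromide to a carbene, which opens other pathways. Nitrogen cannot displace bromide directly at a tribromomethyl carbon, so closure would have to go through elimination to a dibromoalkene and a 5-endo vinylic substitution. The methylene carbon of A8 is flanked by the bromine that becomes C4. A7 requires radical bromination of a hindered methyl group beside an N–H sulfonamide. Removing the tosyl group from a 2-bromoindole is delicate, because nucleophilic conditions can attack C2–Br and reductive ones cleave C–Br.
- Comparison: both plans fix the C4/C6 pattern in the arene from the start and are equal on that point. The key step of the chosen plan stands on closer mechanistic precedent and ends with an acid-labile carbamate, which is easier to remove than a sulfonyl group.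

Key step: step 2

Remarks on the chemistry (assumptions): 6 is used as the commercial free aldehyde, freshly purified because it oligomerises on storage. The silyl ether 2 is concentrated but not purified before the lithiation.

## Route

Step 1
Reactants: 1 2,4,6-tribromophenol
Product: 5 2,4-dibromo-6-(trimethylsilyl)phenyl trifluoromethanesulfonate, via (2,4,6-tribromophenoxy)trimethylsilane 2 (not isolated), via [3,5-dibromo-2-(trimethylsilyloxy)phenyl]lithium 3 (not isolated), via lithium 2,4-dibromo-6-(trimethylsilyl)phenoxide 4 (not isolated)
Conditions: (Me3Si)2NH, THF, reflux, then evaporation; n-BuLi (1.05 equiv), THF, −100 to −80 °C; Tf2O, −100 °C to rt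
Reagents that add atoms: hexamethyldisilazane, C[Si](C)(C)N[Si](C)(C)C; trifluoromethanesulfonic anhydride, O=S(=O)(OS(=O)(=O)C(F)(F)F)C(F)(F)F
Why: O-silylation, bromine–lithium exchange at one of the two equivalent ortho bromines (favoured over the para bromine by the adjacent oxygen), retro-Brook 1,3-silyl shift from oxygen to carbon and O-triflation of the phenoxide make up the standard one-flask route from ortho-bromophenols to ortho-silylaryl triflates. Aryllithium 3 has no ortho leaving group that could be lost at −100 °C, and the symmetry of 1 means either ortho bromine leads to the same product.

Step 2
Reactants: 5 2,4-dibromo-6-(trimethylsilyl)phenyl trifluoromethanesulfonate; 6 tert-butyl (2-oxoethyl)carbamate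
Product: 8 rac-tert-butyl 4,6-dibromo-3-hydroxyindoline-1-carboxylate, via 3,5-dibromo-1,2-didehydrobenzene 7 (not isolated)
Conditions: CsF (3 equiv), MeCN, 0 °C to rt, slow addition of 5 to 6 (2 equiv); aq NH4Cl work-up
Reagents that add atoms: none
Why: CsF attacks silicon of 5 and triflate leaves, releasing aryne 7 without any metal, so both C–Br bonds and the aldehyde survive. The carbamate nitrogen of 6, activated by fluoride through N–H···F hydrogen bonding or deprotonation, adds to the aryne carbon that becomes C7a (N1–C7a), and the aryl anion left on C3a adds to the tethered aldehyde (C3–C3a) to give a cesium alkoxide that is protonated on work-up. The closest known reaction type is the fluoride-triggered annulation of arynes with N-protected α-amino ketones and esters to 3-hydroxyindolines and indolin-3-ones, together with the addition of carbamate N–H groups to arynes in indoline-forming annulations. The five-membered ring closes in the 5-exo-trig mode. The one new stereocentre, C3, forms without any controlling element, so 8 is a racemate; this has no consequence because step 3 removes the centre. The selectivity needed is regioselective nitrogen attack on an unsymmetrical aryne: the bromine next to the triple bond (the future C4 bromine) polarises and distorts it by induction and shields its own side, so the nucleophile goes to the remote carbon and the negative charge develops next to bromine, while the second bromine, meta to C7a, exerts only a weak bias in the opposite sense. Chemoselectivity for nitrogen over the carbonyl oxygen and the product alkoxide is supported by the excess of 6 and the slow release of the aryne. The aldehyde is the most electrophilic carbonyl the tether can carry, which should help ring closure outrun protonation of the aryl anion and loss of the neighbouring bromide.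

Step 3
Reactants: 8 rac-tert-butyl 4,6-dibromo-3-hydroxyindoline-1-carboxylate
Product: 10 4,6-dibromo-1H-indole, via rac-4,6-dibromoindolin-3-ol 9 (not isolated)
Conditions: CF3CO2H, CH2Cl2, 0 °C to rt
Reagents that add atoms: none
Why: Acidolysis of the tert-butyl carbamate is followed by acid-catalysed E1 dehydration of the benzylic alcohol 9, whose cation is stabilised by the ortho amino group; loss of the C2 proton aromatises the ring and removes the racemic centre. The two bromines make the indole a poor nucleophile, which should limit acid-induced self-condensation.

Step 4
Reactants: 10 4,6-dibromo-1H-indole
Product: 11 4,6-dibromo-2-(4,4,5,5-tetramethyl-1,3,2-dioxaborolan-2-yl)-1H-indole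
Conditions: [Ir(OMe)(cod)]2 (1.5 mol %), 4,4′-di-tert-butyl-2,2′-bipyridine (3 mol %), B2pin2 (0.6 equiv), THF, rt to 50 °C
Reagents that add atoms: bis(pinacolato)diboron, CC1(C)OB(OC1(C)C)B1OC(C)(C)C(C)(C)O1
Why: Iridium-catalysed C–H borylation through a tris(boryl) complex of trivalent iridium takes the C2–H bond of an N–H indole first, and here C5–H (between two bromines), C7–H (ortho to bromine) and C3–H (peri to the C4 bromine) are all sterically shielded. Aryl bromides are not attacked by this catalyst, and the limited B2pin2 charge guards against a second borylation.

Step 5
Reactants: 11 4,6-dibromo-2-(4,4,5,5-tetramethyl-1,3,2-dioxaborolan-2-yl)-1H-indole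
Product: 12 2,4,6-tribromo-1H-indole
Conditions: CuBr2 (3 equiv), MeOH/H2O 1:1, 80 °C
Reagents that add atoms: copper dibromide, [Cu+2].[Br-].[Br-]
Why: Copper-mediated bromodeboronation of an aryl pinacol boronate proceeds by transmetalation from boron to divalent copper, oxidation by a second CuBr2 to an aryl bromide complex of trivalent copper and C–Br reductive elimination. Bromine therefore replaces boron at the same carbon, which transfers the regiochemistry of step 4 to C2 and avoids the C3 preference of free electrophilic bromine.

## Compound list

1 | 2,4,6-tribromophenol | Oc1c(Br)cc(Br)cc1Br | starting material
2 | (2,4,6-tribromophenoxy)trimethylsilane | C[Si](C)(C)Oc1c(Br)cc(Br)cc1Br | intermediate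
3 | [3,5-dibromo-2-(trimethylsilyloxy)phenyl]lithium | [Li]c1cc(Br)cc(Br)c1O[Si](C)(C)C | intermediate
4 | lithium 2,4-dibromo-6-(trimethylsilyl)phenoxide | [Li+].[O-]c1c(Br)cc(Br)cc1[Si](C)(C)C | intermediate
5 | 2,4-dibromo-6-(trimethylsilyl)phenyl trifluoromethanesulfonate | C[Si](C)(C)c1cc(Br)cc(Br)c1OS(=O)(=O)C(F)(F)F | intermediate
6 | tert-butyl (2-oxoethyl)carbamate | CC(C)(C)OC(=O)NCC=O | starting material
7 | 3,5-dibromo-1,2-didehydrobenzene | BrC1=CC(Br)=CC#C1 | intermediate
8 | rac-tert-butyl 4,6-dibromo-3-hydroxyindoline-1-carboxylate (racemic at C3) | CC(C)(C)OC(=O)N1CC(O)c2c(Br)cc(Br)cc21 | intermediate
9 | rac-4,6-dibromoindolin-3-ol (racemic at C3) | OC1CNc2cc(Br)cc(Br)c12 | intermediate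
10 | 4,6-dibromo-1H-indole | Brc1cc(Br)c2cc[nH]c2c1 | intermediate
11 | 4,6-dibromo-2-(4,4,5,5-tetramethyl-1,3,2-dioxaborolan-2-yl)-1H-indole | CC1(C)OB(OC1(C)C)c1cc2c(Br)cc(Br)cc2[nH]1 | intermediate
12 | 2,4,6-tribromo-1H-indole | Brc1cc(Br)c2cc(Br)[nH]c2c1 | target

## Step count and least certain steps

Total step count: 5. Longest linear sequence: 5 steps (1 to 12); 6 enters as a commercial partner in step 2.

Step 2 (key step).
- What may go wrong: fluoride may consume 6 by enolisation and self-aldol reaction, or oxygen nucleophiles (the carbonyl oxygen, the product alkoxide) may capture the aryne before N-arylation. The N–H of the carbamate is only weakly acidic, comparable to the α-C–H of the aldehyde. After N-arylation, protonation of the aryl anion or loss of the neighbouring bromide may compete with ring closure. Some nitrogen attack at the aryne carbon beside bromine would erode the regiochemistry.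
- Fallback: it sets out from 5 and returns at 8. Under the same CsF activation, 5 would be combined with methyl N-(tert-butoxycarbonyl)glycinate F1, which has no aldehyde. The aryl anion would then close by acyl substitution at the ester with loss of methoxide, giving tert-butyl 4,6-dibromo-3-oxoindoline-1-carboxylate F2. NaBH4 in MeOH at 0 °C would reduce the ketone of F2 to the alcohol 8. This changes the oxidation level of the electrophile and moves formation of the carbinol into a separate reduction.

Step 5.
- What may go wrong: CuBr2 is itself a brominating agent for indoles, so electrophilic bromination at the free C3 may accompany the ipso exchange. Protodeboronation of the 2-indolyl boronate in hot aqueous methanol may also occur, and the HBr formed may promote hydrolysis of the new C2–Br bond.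
- Fallback: it sets out from 10 and returns at 12. Pyridinium tribromide in t-BuOH would oxidise 10 to 3,3,4,6-tetrabromoindolin-2-one F3. Zn in AcOH at rt would remove the two C3 bromines without touching the aryl bromides, giving 4,6-dibromoindolin-2-one F4. POBr3 with imidazole in refluxing 1,2-dichloroethane would convert the lactam of F4 into the 2-bromoindole 12. The C2 bromine then comes from a carbonyl oxygen and not from a C–B bond.

Step 3.
- What may go wrong: acid-catalysed self-condensation of the 2,3-unsubstituted indole, capture of the C3 benzylic cation by product, or C-alkylation by the tert-butyl cation. All stem from exposing a free indole and a benzylic cation to strong acid together.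
- Fallback: it sets out from 8 and returns at 10. MsCl and Et3N in CH2Cl2 (0 °C to rt, with DBU if the mesylate persists) would eliminate the benzylic mesylate to tert-butyl 4,6-dibromo-1H-indole-1-carboxylate F5. K2CO3 in MeOH would then cleave the indole N-carbamate by methanolysis to give 10. Dehydration and deprotection are both done under basic conditions and no acid is used.

Step 1.
- What may go wrong: exchange at the para bromine or a second exchange, since three C–Br bonds compete for n-BuLi; an incomplete silyl shift would also lower the yield.
- Fallback: it does not set out from a compound of the route; commercial 2,4-dibromophenol F6 replaces 1, and it returns at intermediate 3. N-Iodosuccinimide with catalytic TsOH in MeCN would iodinate the only free ortho position to give 2,4-dibromo-6-iodophenol F7. (Me3Si)2NH would silylate it to (2,4-dibromo-6-iodophenoxy)trimethylsilane F8. n-BuLi at −100 °C would then exchange only the far more reactive C–I bond, which gives aryllithium 3. From 3 the retro-Brook shift to 4 and the triflation to 5 follow as in step 1.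

## Further compounds

F1 | step 2 | methyl N-(tert-butoxycarbonyl)glycinate | COC(=O)CNC(=O)OC(C)(C)C
F2 | step 2 | tert-butyl 4,6-dibromo-3-oxoindoline-1-carboxylate | CC(C)(C)OC(=O)N1CC(=O)c2c(Br)cc(Br)cc21
F3 | step 5 | 3,3,4,6-tetrabromoindolin-2-one | O=C1Nc2cc(Br)cc(Br)c2C1(Br)Br
F4 | step 5 | 4,6-dibromoindolin-2-one | O=C1Cc2c(Br)cc(Br)cc2N1
F5 | step 3 | tert-butyl 4,6-dibromo-1H-indole-1-carboxylate | CC(C)(C)OC(=O)n1ccc2c(Br)cc(Br)cc21
F6 | step 1 | 2,4-dibromophenol | Oc1ccc(Br)cc1Br
F7 | step 1 | 2,4-dibromo-6-iodophenol | Oc1c(I)cc(Br)cc1Br
F8 | step 1 | (2,4-dibromo-6-iodophenoxy)trimethylsilane | C[Si](C)(C)Oc1c(I)cc(Br)cc1Br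
A1 | alternative 1 | 5-aminoindolin-2-one | Nc1ccc2NC(=O)Cc2c1
A2 | alternative 1 | 5-amino-4,6-dibromoindolin-2-one | Nc1c(Br)cc2NC(=O)Cc2c1Br
A3 | alternative 1 | 4,6-dibromoindolin-2-one | O=C1Cc2c(Br)cc(Br)cc2N1
A4 | alternative 2 | 3,5-dibromo-2H-pyran-2-one | O=C1OC=C(Br)C=C1Br
A5 | alternative 2 | tert-butyl 2-[(tert-butyldimethylsilyl)oxy]-4-methoxy-1H-pyrrole-1-carboxylate | COc1cn(C(=O)OC(C)(C)C)c(O[Si](C)(C)C(C)(C)C)c1
A6 | alternative 2 | tert-butyl 4,6-dibromo-2-[(tert-butyldimethylsilyl)oxy]-1H-indole-1-carboxylate | CC(C)(C)OC(=O)n1c(O[Si](C)(C)C(C)(C)C)cc2c(Br)cc(Br)cc21
A7 | alternative 3 | N-[3,5-dibromo-2-(bromomethyl)phenyl]-4-methylbenzenesulfonamide | Cc1ccc(cc1)S(=O)(=O)Nc1cc(Br)cc(Br)c1CBr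
A8 | alternative 3 | N-(3,5-dibromo-6-methylidenecyclohexa-2,4-dien-1-ylidene)-4-methylbenzenesulfonamide | Cc1ccc(cc1)S(=O)(=O)N=C1C=C(Br)C=C(Br)C1=C
A9 | alternative 3 | bromoform | BrC(Br)Br
A10 | alternative 3 | 2,4,6-tribromo-1-tosyl-1H-indole | Cc1ccc(cc1)S(=O)(=O)n1c(Br)cc2c(Br)cc(Br)cc21
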